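**Plan**

- Numbering (ent-kaurane) used throughout: ring A = C1(=O), C2=C3, C4(Me2), C5, C10; C6 = CH2OH on C5; δ-lactone C7(=O)–O–C20H2, spiro at C10; C8 quaternary; ring C = C8, C9, C11, C12, C13, C14; ring D = C8, C14, C13(OH), C16 (methyl = C17), C15(=O).
- Retrosynthesis: C13–C16 is cut first (intramolecular aldol of a 1,4-diketone, opening ring D); then C11–C12 and C8–C14 are cut together (alkylative [3+3] annulation, removing C12–C13–C14 as a 2-methylenepropane-1,3-diyl unit); then C8–C15 and C9–C11 (sulfonyl-carbanion conjugate addition with formyl trapping), the lactone and C9–C10 (Michael addition to methyl acrylate), and C5–C6 (conjugate vinylation of a dienone).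
- Forward: ring A from 4,4-dimethylcyclohexadienone, then the spiro δ-lactone, then ring C in the key step, then ring D by aldol; the C6 and C13 oxygens are unveiled together by ozonolysis of a vinyl group and of the exocyclic methylene.
- Feature that makes the key event possible: C8 is the α-carbon of both the C7 lactone carbonyl and the C15 carbonyl, and C11 hangs on the neighbouring C9, so a C8 enolate / C11 sulfonyl carbanion pair is a 1,3-dinucleophile that fits the three-carbon bridge C12–C13–C14 of six-membered ring C; C13 carries only oxygen and the ring D bond besides, so it can enter as an sp2 carbon bearing a methylene group (latent ketone).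
- Stereochemistry: C5 by rhodium/(R)-BINAP catalysis; C10 (Michael addition anti to the C5 vinyl), C9 (conjugate addition on the C1 face of the spirolactone), C8 (cis-annulation relayed from C9 in the key step) and C13/C16 (bridged aldol through the (Z)-enolate) follow by substrate control.

Key step: step 9

Remark: C11 (sulfone-bearing) and C15 (carbinol) are temporary stereocentres carried as epimer mixtures and left undefined in the SMILES, as is the enol geometry of 15 and 17.

Step 1
Reactants: 1 4,4-dimethylcyclohex-2-en-1-one
Product: 2 4,4-dimethylcyclohexa-2,5-dien-1-one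
Conditions: DDQ, dioxane, reflux
Reagents that add atoms: none
Why: Quinone (DDQ) dehydrogenation of the only enolisable CH2–CH2 unit should give the cross-conjugated dienone, no other direction being open because C4 is quaternary.

Step 2
Reactants: 2 4,4-dimethylcyclohexa-2,5-dien-1-one
Product: 3 (5R)-5-ethenyl-4,4-dimethylcyclohex-2-en-1-one
Conditions: [Rh(cod)2]BF4 (3 mol%), (R)-BINAP, CH2=CHBF3K, toluene–H2O, 100 °C
Reagents that add atoms: potassium vinyltrifluoroborate C=C[B-](F)(F)F.[K+]
Why: Hayashi–Miyaura rhodium-catalysed asymmetric conjugate addition should desymmetrise the two homotopic enone units, (R)-BINAP being chosen by the usual cyclohexenone model to give the (5R) centre (C5 of the target), while the second, now more hindered enone should remain.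

Step 3
Reactants: 3 (5R)-5-ethenyl-4,4-dimethylcyclohex-2-en-1-one
Product: 4 (5R,6Z)-5-ethenyl-6-(hydroxymethylidene)-4,4-dimethylcyclohex-2-en-1-one
Conditions: NaH, HCO2Et, THF (cat. EtOH), 0 °C to rt; aq. HCl
Reagents that add atoms: ethyl formate CCOC=O
Why: Claisen formylation at the only enolisable position (the future C10) should give the chelated hydroxymethylidene ketone, which supplies C20 and the acidic carbon nucleophile for step 4.

Step 4
Reactants: 4 (5R,6Z)-5-ethenyl-6-(hydroxymethylidene)-4,4-dimethylcyclohex-2-en-1-one; 5 methyl acrylate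
Product: 6 methyl 3-[(1S,6R)-6-ethenyl-1-formyl-5,5-dimethyl-2-oxocyclohex-3-en-1-yl]propanoate
Conditions: Et3N (cat.), MeCN, rt
Reagents that add atoms: none
Why: Michael addition of the 2-formyl ketone should create the C10 quaternary centre with the acrylate approaching anti to the adjacent C5 vinyl group, so that the lactone chain (C9) is trans and the formyl carbon (C20) cis to the vinyl group.

Step 5
Reactants: 6 methyl 3-[(1S,6R)-6-ethenyl-1-formyl-5,5-dimethyl-2-oxocyclohex-3-en-1-yl]propanoate
Product: 9 hydroxy spirolactone (C1-OH trans to C20), via hydroxy ketone ester 7 (not isolated), via diol ester 8 (not isolated)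
Conditions: Me4NBH(OAc)3, AcOH–MeCN, −30 °C to rt; then PPTS (cat.), PhH, 50 °C
Reagents that add atoms: none
Why: Triacetoxyborohydride should reduce the aldehyde first, the C20 alkoxyborohydride then delivering hydride intramolecularly to the C1 ketone (Evans–Saksena hydroxyl-directed reduction) so that the C1 hydroxyl is trans to C20, and mild acid should close the δ-lactone through the primary alcohol.

Step 6
Reactants: 9 hydroxy spirolactone
Product: 10 triethylsilyl ether of 9
Conditions: Et3SiOTf, 2,6-lutidine, CH2Cl2, −78 °C
Reagents that add atoms: triethylsilyl trifluoromethanesulfonate CC[Si](CC)(CC)OS(=O)(=O)C(F)(F)F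
Why: Silylation of the hindered allylic alcohol masks ring A as a base-stable allylic silyl ether for the carbanion steps, and the ether is axial on ring A so the C1 side of the lactone stays open.

Step 7
Reactants: 10 triethylsilyl ether of 9
Product: 12 α,β-unsaturated spirolactone (C8=C9), via selenide 11 (not isolated)
Conditions: LDA, THF, −78 °C; PhSeBr; then H2O2, pyridine, CH2Cl2, 0 °C to rt
Reagents that add atoms: none
Why: α-Selenenylation of the lithium lactone enolate followed by selenoxide syn-elimination toward C9, the only carbon with β-hydrogens, should give the unsaturated lactone.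

Step 8
Reactants: 12 α,β-unsaturated spirolactone; 13 methyl phenyl sulfone
Product: 15 C8-hydroxymethylidene lactone bearing CH2SO2Ph at C9, via lithium enolate 14 (not isolated)
Conditions: 13, n-BuLi, THF–DMPU, −78 °C; add 12, −78 to −40 °C; CF3CH2OCHO, −78 to 0 °C; aq. NH4Cl
Reagents that add atoms: 2,2,2-trifluoroethyl formate O=COCC(F)(F)F
Why: Conjugate addition of the α-sulfonyl carbanion should occur on the C1 face of C9 (the C5 face is shielded by the equatorial vinyl group, whereas C1 offers an equatorial hydrogen and an axial silyl ether), setting C9 with C11 cis to C1, and the lactone enolate so formed is trapped regiospecifically at C8 by Claisen formylation.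

Step 9
Reactants: 15 C8-hydroxymethylidene lactone bearing CH2SO2Ph at C9; 16 3-bromo-2-(bromomethyl)prop-1-ene
Product: 18 ring C annulated aldehyde (13-methylene; C8 formyl), via monoalkylated sulfone 17 (not isolated)
Conditions: LDA (2.1 equiv), THF–DMPU, −78 °C; 16, −78 °C to rt
Reagents that add atoms: none
Why: Two equivalents of LDA should give the dianion of 15 (formyl-lactone enolate at C8, α-sulfonyl carbanion at C11); the far more nucleophilic sulfonyl carbanion is alkylated first by one allylic bromide of 16 (intermolecular SN2, C11–C12), and on warming the stabilised C8 enolate closes ring C on the second allylic bromide (C8–C14). The closest known reaction type is the alkylative [3+3] annulation of 1,3-dicarbanions (β-keto ester dianions, bis-sulfone dianions) with 2-methylene-1,3-dihalopropanes. Ring C closes in a 6-(enolexo)-exo-tet mode, both carbonyl carbons (C7, C15) lying outside the new ring. The C8–C14 bond has to form perpendicular to the enolate plane on the face where the C9 side chain (C11) sits, so ring C becomes cis-fused to the lactone and C8 is set by relay from C9, with C14 cis to C11 and the formyl carbon C15 trans; the C11 centre is uncontrolled and is erased in step 11. The step needs C11-before-C8 ordering and C- over O-alkylation: the first follows from the reactivity gap between the two carbanions, the second from the eight-membered ring that O-alkylation would require.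

Step 10
Reactants: 18 ring C annulated aldehyde
Product: 19 C15 carbinol (1-hydroxypropyl at C8)
Conditions: EtMgBr, THF, −78 °C; aq. NH4Cl
Reagents that add atoms: ethylmagnesium bromide CC[Mg]Br
Why: Grignard addition to the aldehyde, far more electrophilic than the lactone, installs C16 and C17, and the new C15 carbinol centre is oxidised in step 12 so its configuration is immaterial.

Step 11
Reactants: 19 C15 carbinol
Product: 21 C1,C15-diol, via desulfonylated silyl ether 20 (not isolated)
Conditions: Na(Hg), Na2HPO4, MeOH–THF, −20 °C; then 1 M HCl, THF, 0 °C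
Reagents that add atoms: none
Why: Reductive desulfonylation with sodium amalgam removes the activating group at C11 without touching the alkenes or the lactone, and the acidic work-up hydrolyses the triethylsilyl ether.

Step 12
Reactants: 21 C1,C15-diol
Product: 22 1,15-diketone (ring A enone; C8 propanoyl)
Conditions: Dess–Martin periodinane, NaHCO3, CH2Cl2, rt
Reagents that add atoms: none
Why: Dess–Martin oxidation converts both secondary alcohols in one operation, regenerating the ring A enone and forming the C15 ethyl ketone.

Step 13
Reactants: 22 1,15-diketone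
Product: 23 1,13,15-triketone 6-aldehyde
Conditions: O3 (measured charge), CH2Cl2, −78 °C; Me2S
Reagents that add atoms: ozone [O-][O+]=O
Why: Ozonolysis should cleave the two electron-rich alkenes (C13 methylene, C5 vinyl) while the electron-poor ring A enone survives a controlled ozone charge, unveiling the C13 ketone and the C6 aldehyde.

Step 14
Reactants: 23 1,13,15-triketone 6-aldehyde
Product: 24 1,13,15-triketone 6-alcohol
Conditions: NaBH(OAc)3, AcOH, PhH, rt
Reagents that add atoms: none
Why: Triacetoxyborohydride reduction is chemoselective for the aldehyde in the presence of the three ketones.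

Step 15
Reactants: 24 1,13,15-triketone 6-alcohol
Product: 25 target compound
Conditions: TiCl4, Bu3N, CH2Cl2, −78 °C; aq. NH4Cl
Reagents that add atoms: none
Why: In this titanium-mediated soft-enolisation intramolecular aldol, bidentate chelation of TiCl4 by the β-keto lactone (C7=O, C15=O) should direct enolisation to C16, and the (Z)-enolate attacks the C13 ketone lying 1,3-diaxial to the C15 carbonyl on ring C to close ring D, which fixes C13 through the bridge and places the C17 methyl endo (toward C11/C12) as in the target, dehydration being impossible at the bridgehead.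

**Compound list**

1 | 4,4-dimethylcyclohex-2-en-1-one | CC1(C)CCC(=O)C=C1 | starting material
2 | 4,4-dimethylcyclohexa-2,5-dien-1-one | CC1(C)C=CC(=O)C=C1 | intermediate
3 | (5R)-5-ethenyl-4,4-dimethylcyclohex-2-en-1-one | O=C1C=CC(C)(C)[C@@H](C=C)C1 | intermediate
4 | (5R,6Z)-5-ethenyl-6-(hydroxymethylidene)-4,4-dimethylcyclohex-2-en-1-one | O/C=C1\C(=O)C=CC(C)(C)[C@H]1C=C | intermediate
5 | methyl acrylate | C=CC(=O)OC | starting material
6 | methyl 3-[(1S,6R)-6-ethenyl-1-formyl-5,5-dimethyl-2-oxocyclohex-3-en-1-yl]propanoate | COC(=O)CC[C@]1(C=O)C(=O)C=CC(C)(C)[C@H]1C=C | intermediate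
7 | methyl 3-[(1S,6R)-6-ethenyl-1-(hydroxymethyl)-5,5-dimethyl-2-oxocyclohex-3-en-1-yl]propanoate | COC(=O)CC[C@]1(CO)C(=O)C=CC(C)(C)[C@H]1C=C | intermediate
8 | methyl 3-[(1S,2R,6R)-6-ethenyl-2-hydroxy-1-(hydroxymethyl)-5,5-dimethylcyclohex-3-en-1-yl]propanoate | COC(=O)CC[C@]1(CO)[C@H](O)C=CC(C)(C)[C@H]1C=C | intermediate
9 | (6S,7R,11R)-11-ethenyl-7-hydroxy-10,10-dimethyl-2-oxaspiro[5.5]undec-8-en-3-one (C1-OH trans to C20; C5 vinyl cis to C20) | O=C1CC[C@]2(CO1)[C@H](O)C=CC(C)(C)[C@H]2C=C | intermediate
10 | (6S,7R,11R)-11-ethenyl-10,10-dimethyl-7-(triethylsilyloxy)-2-oxaspiro[5.5]undec-8-en-3-one | O=C1CC[C@]2(CO1)[C@H](O[Si](CC)(CC)CC)C=CC(C)(C)[C@H]2C=C | intermediate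
11 | 4-(phenylselanyl) derivative of 10 (C8 selenide; epimers at C8) | O=C1C([Se]c3ccccc3)C[C@]2(CO1)[C@H](O[Si](CC)(CC)CC)C=CC(C)(C)[C@H]2C=C | intermediate
12 | 11-ethenyl-10,10-dimethyl-7-(triethylsilyloxy)-2-oxaspiro[5.5]undeca-4,8-dien-3-one (C8=C9 unsaturated lactone; spiro, C1 and C5 centres as in 10) | O=C1C=C[C@]2(CO1)[C@H](O[Si](CC)(CC)CC)C=CC(C)(C)[C@H]2C=C | intermediate
13 | methyl phenyl sulfone | CS(=O)(=O)c1ccccc1 | starting material
14 | lithium enolate of the C9 conjugate adduct (CH2SO2Ph on C9 cis to C1 across the lactone) | [Li]OC1=C[C@@H](CS(=O)(=O)c2ccccc2)[C@]3(CO1)[C@H](O[Si](CC)(CC)CC)C=CC(C)(C)[C@H]3C=C | intermediate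
15 | C8-(hydroxymethylidene) spirolactone with (phenylsulfonyl)methyl at C9 (C11 cis to C1), C1-OSiEt3, C5-vinyl | O=S(=O)(c1ccccc1)C[C@@H]1C(=CO)C(=O)OC[C@]12[C@H](O[Si](CC)(CC)CC)C=CC(C)(C)[C@H]2C=C | intermediate
16 | 3-bromo-2-(bromomethyl)prop-1-ene | C=C(CBr)CBr | starting material
17 | C11-[2-(bromomethyl)prop-2-en-1-yl] derivative of 15 (C11 epimers) | O=S(=O)(c1ccccc1)C(CC(=C)CBr)[C@@H]1C(=CO)C(=O)OC[C@]12[C@H](O[Si](CC)(CC)CC)C=CC(C)(C)[C@H]2C=C | intermediate
18 | tricyclic aldehyde: 13-methylenecyclohexane ring C cis-fused to the lactone at C8–C9; C8 bears CHO (C15) trans to C11; C11-SO2Ph (epimers); C1-OSiEt3; C5-vinyl | O=C[C@]23CC(=C)CC(S(=O)(=O)c4ccccc4)[C@H]2[C@]1(COC3=O)[C@H](O[Si](CC)(CC)CC)C=CC(C)(C)[C@H]1C=C | intermediate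
19 | C15 carbinol of 18: C8 bears CH(OH)CH2CH3 (C15 epimers) | CCC(O)[C@]23CC(=C)CC(S(=O)(=O)c4ccccc4)[C@H]2[C@]1(COC3=O)[C@H](O[Si](CC)(CC)CC)C=CC(C)(C)[C@H]1C=C | intermediate
20 | desulfonylated silyl ether (C11 = CH2) | CCC(O)[C@]23CC(=C)CC[C@H]2[C@]1(COC3=O)[C@H](O[Si](CC)(CC)CC)C=CC(C)(C)[C@H]1C=C | intermediate
21 | C1,C15-diol: 13-methylene tricycle with C1-OH, C8-CH(OH)Et, C5-vinyl | CCC(O)[C@]23CC(=C)CC[C@H]2[C@]1(COC3=O)[C@H](O)C=CC(C)(C)[C@H]1C=C | intermediate
22 | 1,15-diketone: ring A 2-en-1-one, C8 propanoyl, 13-methylene, C5-vinyl | CCC(=O)[C@]23CC(=C)CC[C@H]2[C@]1(COC3=O)C(=O)C=CC(C)(C)[C@H]1C=C | intermediate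
23 | 1,13,15-triketone with C6 aldehyde on C5 | CCC(=O)[C@]23CC(=O)CC[C@H]2[C@]1(COC3=O)C(=O)C=CC(C)(C)[C@H]1C=O | intermediate
24 | 1,13,15-triketone with C6 CH2OH on C5 | CCC(=O)[C@]23CC(=O)CC[C@H]2[C@]1(COC3=O)C(=O)C=CC(C)(C)[C@H]1CO | intermediate
25 | CNP0533761.1: 6,13-dihydroxy-1,15-dioxo-6,7-seco-ent-kaur-2-en-7,20-olide, 16-methyl endo | C[C@H]1C(=O)[C@]23C[C@@]1(O)CC[C@H]2[C@]1(COC3=O)C(=O)C=CC(C)(C)[C@H]1CO | target

Total steps: 15. Longest linear sequence: 15 steps (1 to 25).

**Steps most likely to fail**

Step 8. The sulfonyl carbanion may add 1,2 to the lactone carbonyl, or attack C9 with insufficient facial selectivity (from the C5 face). The fallback sets out from 12 and replaces steric control by internal delivery. The silyl ether is removed (Bu4NF, THF) to give the unsaturated hydroxy spirolactone F1. Its lithium alkoxide (LiN(SiMe3)2, −78 °C) then directs LiCH2SO2Ph to the C1 face of C9 (alkoxide-directed conjugate addition), and formate trapping as before gives the C1-hydroxy analogue of 15, F2. Silylation of both hydroxyls (Et3SiOTf, 2,6-lutidine) gives the bis(triethylsilyl) derivative F3, whose labile enol silyl ether is hydrolysed (K2CO3, MeOH, 0 °C), and the route is rejoined at 15.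

Step 15. Enolisation may occur at the wrong ketone (C12/C14 of the cyclohexanone), or the kinetic C16 configuration may be lost through retro-aldol equilibration. The fallback sets out from 24 and separates ring closure from the setting of C16. A reversible, thermodynamically controlled aldol (K2CO3, MeOH), for which the bicyclo[3.2.1]octane closure is the least strained outcome, should give 25 together with its 16-epimer F4. The mixture is converted (Me3SiOTf, Et3N) into the tris(trimethylsilyl) 15,16-enol ether F5, and low-temperature acidic desilylation protonates C16 from the open exo face, placing the methyl endo and returning to 25.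

Step 9. Two molecules may be joined through one dibromide (oligomerisation), or ring closure by the weakly nucleophilic formyl-lactone enolate may be sluggish. The fallback sets out from 15 and divides the annulation into two mechanistically different bond formations. The sulfonyl carbanion is alkylated with one equivalent of 16 at −78 °C and the allylic bromide 17 is isolated. Ring C is then closed by a palladium-catalysed Tsuji–Trost allylic alkylation (Pd(PPh3)4, K2CO3, THF), in which O-allylation is reversible at zerovalent palladium and the same axial bond formation should give cis-fused 18, where the route is rejoined.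

Further compounds
F1 | step 8 | unsaturated hydroxy spirolactone (12 without the silyl group) | O=C1C=C[C@]2(CO1)[C@H](O)C=CC(C)(C)[C@H]2C=C
F2 | step 8 | C1-hydroxy analogue of 15 | O=S(=O)(c1ccccc1)C[C@@H]1C(=CO)C(=O)OC[C@]12[C@H](O)C=CC(C)(C)[C@H]2C=C
F3 | step 8 | bis(triethylsilyl) derivative of F2 (enol and C1 silyl ethers) | O=S(=O)(c1ccccc1)C[C@@H]1C(=CO[Si](CC)(CC)CC)C(=O)OC[C@]12[C@H](O[Si](CC)(CC)CC)C=CC(C)(C)[C@H]2C=C
F4 | step 15 | 16-epimer of 25 (methyl exo) | C[C@@H]1C(=O)[C@]23C[C@@]1(O)CC[C@H]2[C@]1(COC3=O)C(=O)C=CC(C)(C)[C@H]1CO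
F5 | step 15 | tris(trimethylsilyl) 15,16-enol ether of 25 (O6, O13 and O15 silylated) | CC1=C(O[Si](C)(C)C)[C@]23C[C@@]1(O[Si](C)(C)C)CC[C@H]2[C@]1(COC3=O)C(=O)C=CC(C)(C)[C@H]1CO[Si](C)(C)C
F0 | step 9 | none | none
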